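**Retrosynthetic overview**
- Target ⇒ hydrogenolysis of two aryl benzyl ethers; the carbinol centre comes from chelation-controlled reduction of an α-aryloxy ketone, itself assembled from the ring C phenol, ethyl (S)-lactate (Mitsunobu, inversion) and a ring D aryl Grignard reagent through a Weinreb amide.
- The C2 and C3 methyls ⇐ trans-2,3-diester (LiAlH4, mesylation, hydride); C4H2 ⇐ C4–OH by ionic reduction, made easy by the para benzyloxy group on ring A.
- Feature used: in ring B, C1 (bearing ring C) and C4 (the CH2) are both benzylic carbons on ring A (at C8a and C4a), and C2/C3 carry trans one-carbon groups. Ring B is therefore the [4+2] adduct of a ring A o-quinodimethane (C1–C8a–C4a–C4) and a fumarate (C2–C3), made by photoenolisation of a 2-benzylbenzaldehyde on a titanium–TADDOL template, forming C1–C2 and C3–C4.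
- 2-Benzylbenzaldehyde ⇐ Br/Li exchange and DMF on a bromodiarylmethane ⇐ ring C Grignard reagent + 6-bromo-O-benzylisovanillin, then Et3SiH/TFA. The formyl group is introduced last, because a diaryl carbinol next to an ortho acetal would cyclise to phthalan or isobenzofuran products under acid.
- Ring order: rings A, C and D are bought as arenes; ring B is the only ring formed (step 6).

Key step: step 6

Numbering: tetralin C1 bears ring C, C2 and C3 bear the methyls, C4 is the CH2, ring A is the fused arene, ring D is the terminal guaiacyl ring; Cα is the carbinol carbon and Cβ the aryloxy-bearing carbon of the propanol chain.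
Assumption: the TADDOL antipode that gives the 1S series cannot be assigned by analogy alone; the sense of induction is to be established in a test cycloaddition.

**Step 1**
Reactants: 1 4-bromo-2-methoxyphenol
Product: 2 1-(allyloxy)-4-bromo-2-methoxybenzene
Conditions: allyl bromide, K2CO3, DMF, rt
Reagents that add atoms: allyl bromide, C=CCBr
Why: Williamson ether synthesis, the phenoxide displacing bromide from allyl bromide by SN2.

**Step 2**
Reactants: 3 3-(benzyloxy)-4-methoxybenzaldehyde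
Product: 4 5-(benzyloxy)-2-bromo-4-methoxybenzaldehyde
Conditions: Br2, NaOAc, AcOH, rt
Reagents that add atoms: bromine, BrBr
Why: Electrophilic aromatic bromination goes para to the benzyloxy group (the 4-methoxy group is tied up in conjugation with the para formyl group), the usual regiochemistry of 3,4-dialkoxybenzaldehydes.

**Step 3**
Reactants: 2 1-(allyloxy)-4-bromo-2-methoxybenzene; 4 5-(benzyloxy)-2-bromo-4-methoxybenzaldehyde
Product: 6 [4-(allyloxy)-3-methoxyphenyl][5-(benzyloxy)-2-bromo-4-methoxyphenyl]methanol (racemic), via aryl Grignard reagent 5 (not isolated)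
Conditions: Mg, THF, rt; then 4, 0 °C; sat. aq. NH4Cl
Reagents that add atoms: none
Why: Grignard formation and 1,2-addition to the aldehyde, the aryl bromide of 4 being inert to the arylmagnesium reagent at 0 °C; the carbinol centre is racemic and is removed in step 4.

**Step 4**
Reactants: 6 [4-(allyloxy)-3-methoxyphenyl][5-(benzyloxy)-2-bromo-4-methoxyphenyl]methanol
Product: 7 1-(allyloxy)-4-[5-(benzyloxy)-2-bromo-4-methoxybenzyl]-2-methoxybenzene
Conditions: Et3SiH, TFA, CH2Cl2, 0 °C
Reagents that add atoms: none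
Why: Ionic hydrogenation: the carbinol ionises to a diarylmethyl cation stabilised by the para allyloxy and para methoxy groups and takes hydride from Et3SiH, with no acid-sensitive neighbour present at this stage.

**Step 5**
Reactants: 7 1-(allyloxy)-4-[5-(benzyloxy)-2-bromo-4-methoxybenzyl]-2-methoxybenzene
Product: 9 2-[4-(allyloxy)-3-methoxybenzyl]-4-(benzyloxy)-5-methoxybenzaldehyde, via aryllithium 8 (not isolated)
Conditions: n-BuLi, THF, −78 °C; then DMF, −78 °C to 0 °C; 1 M HCl
Reagents that add atoms: N,N-dimethylformamide, CN(C)C=O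
Why: Bromine–lithium exchange followed by formylation with DMF (Bouveault aldehyde synthesis); exchange at −78 °C is faster than deprotonation of the diarylmethane CH2.

**Step 6**
Reactants: 9 2-[4-(allyloxy)-3-methoxybenzyl]-4-(benzyloxy)-5-methoxybenzaldehyde; 10 dimethyl fumarate
Product: 12 dimethyl (1S,2R,3S,4S)-1-[4-(allyloxy)-3-methoxyphenyl]-7-(benzyloxy)-4-hydroxy-6-methoxy-1,2,3,4-tetrahydronaphthalene-2,3-dicarboxylate, via hydroxy-o-quinodimethane 11 (not isolated)
Conditions: Ti(OiPr)4 (2 equiv), TADDOL (2.2 equiv, the enantiomer that delivers the 1S series), toluene, hν (366 nm), rt, Ar; then aq. NaHCO3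
Reagents that add atoms: none
Why: Proposed new method: n,π* excitation of aldehyde 9 and a 1,5-hydrogen shift from the diarylmethane CH2 give the (E,E)-dienol 11, which as its titanium dienolate adds fumarate 10 in a concerted suprafacial [4+2] cycloaddition; the closest known reactions are the photoenolisation/Diels–Alder trapping of 2-benzylbenzaldehydes with fumarates and the Ti(OiPr)4/TADDOL-mediated enantioselective photoenol Diels–Alder reaction of 2-methylbenzaldehydes, joined here on an aryl-substituted dienol with a diester dienophile. Ring B closes by this intermolecular [4+2] cycloaddition (six-membered, bonds C1–C2 and C3–C4), which restores the aromaticity of ring A. C1 and C4 come out cis because both the aryl and the hydroxyl group sit outward on the dienol; C3 is set cis to the C4 hydroxyl because titanium bridges the dienolate oxygen and the carbonyl of the adjacent ester (endo); C2 is trans to C3 from the E geometry of the fumarate and so trans to ring C; the absolute sense (1S) is set by the TADDOL diolate on titanium, which blocks one diene face. The step needs the templated endo pairing to outrun the untemplated hydrogen-bonded cycloaddition (expected to put the C2 ester cis to ring C) and needs one diene face; stoichiometric titanium alkoxide, which captures the dienol as it forms, and the C2-symmetric ligand are meant to secure both.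

**Step 7**
Reactants: 12 dimethyl (1S,2R,3S,4S)-1-[4-(allyloxy)-3-methoxyphenyl]-7-(benzyloxy)-4-hydroxy-6-methoxy-1,2,3,4-tetrahydronaphthalene-2,3-dicarboxylate
Product: 13 dimethyl (1S,2R,3R)-1-[4-(allyloxy)-3-methoxyphenyl]-7-(benzyloxy)-6-methoxy-1,2,3,4-tetrahydronaphthalene-2,3-dicarboxylate
Conditions: Et3SiH (excess), TFA, CH2Cl2, −20 to 0 °C
Reagents that add atoms: none
Why: Ionic hydrogenation: the C4 hydroxyl is para to the C7 benzyloxy group, so acid gives a stabilised benzylic cation that excess Et3SiH should reduce before it loses a proton; C1–C3 are untouched.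

**Step 8**
Reactants: 13 dimethyl (1S,2R,3R)-1-[4-(allyloxy)-3-methoxyphenyl]-7-(benzyloxy)-6-methoxy-1,2,3,4-tetrahydronaphthalene-2,3-dicarboxylate
Product: 14 [(1S,2R,3R)-1-[4-(allyloxy)-3-methoxyphenyl]-7-(benzyloxy)-6-methoxy-1,2,3,4-tetrahydronaphthalene-2,3-diyl]dimethanol
Conditions: LiAlH4, THF, 0 °C to rt
Reagents that add atoms: none
Why: Hydride reduction of both esters to primary alcohols; the aryl ethers and the all-equatorial stereocentres are inert.

**Step 9**
Reactants: 14 [(1S,2R,3R)-1-[4-(allyloxy)-3-methoxyphenyl]-7-(benzyloxy)-6-methoxy-1,2,3,4-tetrahydronaphthalene-2,3-diyl]dimethanol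
Product: 15 [(1S,2R,3R)-1-[4-(allyloxy)-3-methoxyphenyl]-7-(benzyloxy)-6-methoxy-1,2,3,4-tetrahydronaphthalene-2,3-diyl]bis(methylene) dimethanesulfonate
Conditions: MsCl, Et3N, CH2Cl2, 0 °C
Reagents that add atoms: methanesulfonyl chloride, CS(=O)(=O)Cl
Why: Sulfonylation of both primary alcohols, fast enough at 0 °C to outrun cyclisation to a tetrahydrofuran.

**Step 10**
Reactants: 15 [(1S,2R,3R)-1-[4-(allyloxy)-3-methoxyphenyl]-7-(benzyloxy)-6-methoxy-1,2,3,4-tetrahydronaphthalene-2,3-diyl]bis(methylene) dimethanesulfonate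
Product: 16 (1S,2S,3R)-1-[4-(allyloxy)-3-methoxyphenyl]-7-(benzyloxy)-6-methoxy-2,3-dimethyl-1,2,3,4-tetrahydronaphthalene
Conditions: LiEt3BH, THF, 0 °C to rt
Reagents that add atoms: none
Why: SN2 displacement of the two primary mesylates by hydride gives the methyl groups without touching a stereocentre (the descriptor at C2 changes only through substituent priorities).

**Step 11**
Reactants: 16 (1S,2S,3R)-1-[4-(allyloxy)-3-methoxyphenyl]-7-(benzyloxy)-6-methoxy-2,3-dimethyl-1,2,3,4-tetrahydronaphthalene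
Product: 17 4-[(1S,2S,3R)-7-(benzyloxy)-6-methoxy-2,3-dimethyl-1,2,3,4-tetrahydronaphthalen-1-yl]-2-methoxyphenol
Conditions: Pd(PPh3)4 (5 mol %), morpholine, THF, rt
Reagents that add atoms: none
Why: Tsuji–Trost deallylation: zerovalent palladium ionises the allyl aryl ether to a π-allyl complex that morpholine intercepts, leaving the benzyl ether in place.

**Step 12**
Reactants: 17 4-[(1S,2S,3R)-7-(benzyloxy)-6-methoxy-2,3-dimethyl-1,2,3,4-tetrahydronaphthalen-1-yl]-2-methoxyphenol; 18 ethyl (S)-lactate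
Product: 19 ethyl (R)-2-{4-[(1S,2S,3R)-7-(benzyloxy)-6-methoxy-2,3-dimethyl-1,2,3,4-tetrahydronaphthalen-1-yl]-2-methoxyphenoxy}propanoate
Conditions: PPh3, DIAD, THF, 0 °C to rt
Reagents that add atoms: none
Why: Mitsunobu reaction: the phenoxide displaces the activated lactate hydroxyl by SN2 with inversion, (S) to (R), which sets Cβ.

**Step 13**
Reactants: 19 ethyl (R)-2-{4-[(1S,2S,3R)-7-(benzyloxy)-6-methoxy-2,3-dimethyl-1,2,3,4-tetrahydronaphthalen-1-yl]-2-methoxyphenoxy}propanoate
Product: 20 (R)-2-{4-[(1S,2S,3R)-7-(benzyloxy)-6-methoxy-2,3-dimethyl-1,2,3,4-tetrahydronaphthalen-1-yl]-2-methoxyphenoxy}-N-methoxy-N-methylpropanamide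
Conditions: MeNH(OMe)·HCl, i-PrMgCl, THF, −20 °C
Reagents that add atoms: N,O-dimethylhydroxylamine hydrochloride, CNOC.Cl
Why: Weinreb amide formation by acyl substitution of the ester with the chloromagnesium amide at low temperature, conditions under which the α-aryloxy centre should not enolise.

**Step 14**
Reactants: 1 4-bromo-2-methoxyphenol
Product: 21 1-(benzyloxy)-4-bromo-2-methoxybenzene
Conditions: benzyl bromide, K2CO3, DMF, rt
Reagents that add atoms: benzyl bromide, BrCc1ccccc1
Why: Williamson ether synthesis.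

**Step 15**
Reactants: 21 1-(benzyloxy)-4-bromo-2-methoxybenzene; 20 (R)-2-{4-[(1S,2S,3R)-7-(benzyloxy)-6-methoxy-2,3-dimethyl-1,2,3,4-tetrahydronaphthalen-1-yl]-2-methoxyphenoxy}-N-methoxy-N-methylpropanamide
Product: 23 (R)-1-[4-(benzyloxy)-3-methoxyphenyl]-2-{4-[(1S,2S,3R)-7-(benzyloxy)-6-methoxy-2,3-dimethyl-1,2,3,4-tetrahydronaphthalen-1-yl]-2-methoxyphenoxy}propan-1-one, via aryl Grignard reagent 22 (not isolated)
Conditions: Mg, THF, rt; then 20, THF, 0 °C; cold 1 M HCl
Reagents that add atoms: none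
Why: Weinreb ketone synthesis: the aryl Grignard reagent adds once and the chelated tetrahedral intermediate collapses only on acidic quench, so Cβ is kept and no tertiary alcohol forms.

**Step 16**
Reactants: 23 (R)-1-[4-(benzyloxy)-3-methoxyphenyl]-2-{4-[(1S,2S,3R)-7-(benzyloxy)-6-methoxy-2,3-dimethyl-1,2,3,4-tetrahydronaphthalen-1-yl]-2-methoxyphenoxy}propan-1-one
Product: 24 (1S,2R)-1-[4-(benzyloxy)-3-methoxyphenyl]-2-{4-[(1S,2S,3R)-7-(benzyloxy)-6-methoxy-2,3-dimethyl-1,2,3,4-tetrahydronaphthalen-1-yl]-2-methoxyphenoxy}propan-1-ol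
Conditions: Zn(BH4)2, Et2O–CH2Cl2, −20 °C
Reagents that add atoms: none
Why: Chelation-controlled (Cram chelate) hydride reduction: zinc ties the carbonyl oxygen to the aryloxy oxygen (helped by the ortho methoxy group) and hydride enters from the face carrying the Cβ hydrogen, which gives the erythro (Cα S, Cβ R) alcohol.

**Step 17**
Reactants: 24 (1S,2R)-1-[4-(benzyloxy)-3-methoxyphenyl]-2-{4-[(1S,2S,3R)-7-(benzyloxy)-6-methoxy-2,3-dimethyl-1,2,3,4-tetrahydronaphthalen-1-yl]-2-methoxyphenoxy}propan-1-ol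
Product: 25 (1S,2R)-1-(4-hydroxy-3-methoxyphenyl)-2-{4-[(1S,2S,3R)-7-hydroxy-6-methoxy-2,3-dimethyl-1,2,3,4-tetrahydronaphthalen-1-yl]-2-methoxyphenoxy}propan-1-ol (CID53359464)
Conditions: H2 (1 atm), 10% Pd/C, EtOAc–EtOH, rt
Reagents that add atoms: none
Why: Hydrogenolysis of the two aryl benzyl ethers, which under neutral conditions should be much faster than cleavage of the benzylic alcohol or the alkyl aryl ether.

**Compound list**
1 | 4-bromo-2-methoxyphenol | COc1cc(Br)ccc1O | starting material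
2 | 1-(allyloxy)-4-bromo-2-methoxybenzene | C=CCOc1ccc(Br)cc1OC | intermediate
3 | 3-(benzyloxy)-4-methoxybenzaldehyde | COc1ccc(C=O)cc1OCc1ccccc1 | starting material
4 | 5-(benzyloxy)-2-bromo-4-methoxybenzaldehyde | COc1cc(Br)c(C=O)cc1OCc1ccccc1 | intermediate
5 | [4-(allyloxy)-3-methoxyphenyl]magnesium bromide | C=CCOc1ccc([Mg]Br)cc1OC | intermediate (not isolated)
6 | [4-(allyloxy)-3-methoxyphenyl][5-(benzyloxy)-2-bromo-4-methoxyphenyl]methanol, racemic | C=CCOc1ccc(C(O)c2cc(OCc3ccccc3)c(OC)cc2Br)cc1OC | intermediate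
7 | 1-(allyloxy)-4-[5-(benzyloxy)-2-bromo-4-methoxybenzyl]-2-methoxybenzene | C=CCOc1ccc(Cc2cc(OCc3ccccc3)c(OC)cc2Br)cc1OC | intermediate
8 | {2-[4-(allyloxy)-3-methoxybenzyl]-4-(benzyloxy)-5-methoxyphenyl}lithium | C=CCOc1ccc(Cc2cc(OCc3ccccc3)c(OC)cc2[Li])cc1OC | intermediate (not isolated)
9 | 2-[4-(allyloxy)-3-methoxybenzyl]-4-(benzyloxy)-5-methoxybenzaldehyde | C=CCOc1ccc(Cc2cc(OCc3ccccc3)c(OC)cc2C=O)cc1OC | intermediate (key-step precursor)
10 | dimethyl fumarate | COC(=O)/C=C/C(=O)OC | starting material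
11 | (E)-{(6E)-6-[4-(allyloxy)-3-methoxybenzylidene]-4-(benzyloxy)-3-methoxycyclohexa-2,4-dien-1-ylidene}methanol (photoenol) | O/C=C1\C=C(OC)C(OCc2ccccc2)=C/C1=C\c3ccc(OCC=C)c(OC)c3 | intermediate (not isolated)
12 | dimethyl (1S,2R,3S,4S)-1-[4-(allyloxy)-3-methoxyphenyl]-7-(benzyloxy)-4-hydroxy-6-methoxy-1,2,3,4-tetrahydronaphthalene-2,3-dicarboxylate | C=CCOc1ccc([C@H]2c3cc(OCc4ccccc4)c(OC)cc3[C@@H](O)[C@@H](C(=O)OC)[C@@H]2C(=O)OC)cc1OC | intermediate (key-step product)
13 | dimethyl (1S,2R,3R)-1-[4-(allyloxy)-3-methoxyphenyl]-7-(benzyloxy)-6-methoxy-1,2,3,4-tetrahydronaphthalene-2,3-dicarboxylate | C=CCOc1ccc([C@H]2c3cc(OCc4ccccc4)c(OC)cc3C[C@@H](C(=O)OC)[C@@H]2C(=O)OC)cc1OC | intermediate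
14 | [(1S,2R,3R)-1-[4-(allyloxy)-3-methoxyphenyl]-7-(benzyloxy)-6-methoxy-1,2,3,4-tetrahydronaphthalene-2,3-diyl]dimethanol | C=CCOc1ccc([C@H]2c3cc(OCc4ccccc4)c(OC)cc3C[C@@H](CO)[C@@H]2CO)cc1OC | intermediate
15 | bis-mesylate of 14 | C=CCOc1ccc([C@H]2c3cc(OCc4ccccc4)c(OC)cc3C[C@@H](COS(C)(=O)=O)[C@@H]2COS(C)(=O)=O)cc1OC | intermediate
16 | (1S,2S,3R)-1-[4-(allyloxy)-3-methoxyphenyl]-7-(benzyloxy)-6-methoxy-2,3-dimethyl-1,2,3,4-tetrahydronaphthalene | C=CCOc1ccc([C@H]2c3cc(OCc4ccccc4)c(OC)cc3C[C@@H](C)[C@@H]2C)cc1OC | intermediate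
17 | 4-[(1S,2S,3R)-7-(benzyloxy)-6-methoxy-2,3-dimethyl-1,2,3,4-tetrahydronaphthalen-1-yl]-2-methoxyphenol | Oc1ccc([C@H]2c3cc(OCc4ccccc4)c(OC)cc3C[C@@H](C)[C@@H]2C)cc1OC | intermediate
18 | ethyl (S)-lactate | CCOC(=O)[C@H](C)O | starting material
19 | ethyl (R)-2-aryloxypropanoate (aryl = ring C of 17) | CCOC(=O)[C@@H](C)Oc1ccc([C@H]2c3cc(OCc4ccccc4)c(OC)cc3C[C@@H](C)[C@@H]2C)cc1OC | intermediate
20 | (R)-N-methoxy-N-methyl-2-aryloxypropanamide (Weinreb amide) | CON(C)C(=O)[C@@H](C)Oc1ccc([C@H]2c3cc(OCc4ccccc4)c(OC)cc3C[C@@H](C)[C@@H]2C)cc1OC | intermediate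
21 | 1-(benzyloxy)-4-bromo-2-methoxybenzene | COc1cc(Br)ccc1OCc1ccccc1 | intermediate
22 | [4-(benzyloxy)-3-methoxyphenyl]magnesium bromide | COc1cc([Mg]Br)ccc1OCc1ccccc1 | intermediate (not isolated)
23 | (R)-1-[4-(benzyloxy)-3-methoxyphenyl]-2-aryloxypropan-1-one | COc1cc(C(=O)[C@@H](C)Oc2ccc([C@H]3c4cc(OCc5ccccc5)c(OC)cc4C[C@@H](C)[C@@H]3C)cc2OC)ccc1OCc1ccccc1 | intermediate
24 | (1S,2R)-1-[4-(benzyloxy)-3-methoxyphenyl]-2-aryloxypropan-1-ol (bis-benzyl ether of the target) | COc1cc([C@H](O)[C@@H](C)Oc2ccc([C@H]3c4cc(OCc5ccccc5)c(OC)cc4C[C@@H](C)[C@@H]3C)cc2OC)ccc1OCc1ccccc1 | intermediate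
25 | (1S,2R)-1-(4-hydroxy-3-methoxyphenyl)-2-{4-[(1S,2S,3R)-7-hydroxy-6-methoxy-2,3-dimethyl-1,2,3,4-tetrahydronaphthalen-1-yl]-2-methoxyphenoxy}propan-1-ol | COc1cc([C@H](O)[C@@H](C)Oc2ccc([C@H]3c4cc(O)c(OC)cc4C[C@@H](C)[C@@H]3C)cc2OC)ccc1O | target

**Totals**
Total step count: 17. Longest linear sequence: 15 steps (1 → 2 → 6 → 7 → 9 → 12 → 13 → 14 → 15 → 16 → 17 → 19 → 20 → 23 → 24 → 25).

**Steps most likely to fail**

1. Step 6 (the labelled step). The titanium–TADDOL template may discriminate poorly between the two faces of the aryl-substituted dienol. Part of the dienol may also react through the untemplated, hydrogen-bonded cycloaddition, which would erode both the 1S configuration and the 1,2-trans pairing. Ester exchange with isopropoxide would be harmless, since all ester groups are later reduced. The fallback uses auxiliary control and sets out from aldehyde 9. Irradiation at 350 nm in toluene without titanium, in the presence of bis[(R)-2-methoxy-2-oxo-1-phenylethyl] fumarate F1 (from fumaryl chloride and methyl (R)-mandelate with pyridine), should give bis[(R)-2-methoxy-2-oxo-1-phenylethyl] (1S,2S,3R,4S)-1-[4-(allyloxy)-3-methoxyphenyl]-7-(benzyloxy)-4-hydroxy-6-methoxy-1,2,3,4-tetrahydronaphthalene-2,3-dicarboxylate F2. Mandelate-derived fumarates are a dienophile class known to add to hydroxy-aryl-o-quinodimethanes with high face selectivity. The auxiliary fixes C1; the (R) antipode is chosen by analogy with the known sense of induction of mandelate fumarates. The untemplated mode is expected to leave the C2 ester cis to ring C. Et3SiH/TFA then removes the C4 hydroxyl to give the (1S,2S,3S) deoxy diester F3. NaOMe in MeOH exchanges the mandelyl for methyl esters and should equilibrate the enolisable C2 and C3 to the all-equatorial 1,2-trans-2,3-trans diester. That is compound 13, where the route is rejoined.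

2. Step 16. Chelation by the weakly basic aryloxy oxygen may be incomplete, giving a threo/erythro mixture, and ketone 23 may enolise at Cβ while it is handled. The fallback forms the Cα–aryl bond instead and sets out from ester 19. i-Bu2AlH in CH2Cl2 at −78 °C gives (R)-2-{4-[(1S,2S,3R)-7-(benzyloxy)-6-methoxy-2,3-dimethyl-1,2,3,4-tetrahydronaphthalen-1-yl]-2-methoxyphenoxy}propanal F5, used at once. [4-(Benzyloxy)-3-methoxyphenyl]titanium triisopropoxide F6 (from Grignard reagent 22 and ClTi(OiPr)3) is a non-chelating aryl donor and should add in the Felkin–Anh sense anti to the aryloxy group. This gives the erythro alcohol 24 directly, bypassing 20 and 23.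

3. Step 7. The C4 cation may lose the C3 proton (E1) to give the conjugated 3,4-alkene and so scramble C3, or the acid may start to cleave the benzyl ether. The fallback is radical deoxygenation (Barton–McCombie) and sets out from alcohol 12. 1,1'-Thiocarbonyldiimidazole with DMAP in THF gives dimethyl (1S,2R,3S,4S)-1-[4-(allyloxy)-3-methoxyphenyl]-7-(benzyloxy)-4-[(1H-imidazol-1-ylcarbonothioyl)oxy]-6-methoxy-1,2,3,4-tetrahydronaphthalene-2,3-dicarboxylate F4. Bu3SnH and AIBN in toluene at 90 °C then cleave the C4–O bond through the benzylic radical without any cation, returning to 13.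

**Further compounds**
F1 | step 6 | bis[(R)-2-methoxy-2-oxo-1-phenylethyl] fumarate | COC(=O)[C@@H](c1ccccc1)OC(=O)/C=C/C(=O)O[C@H](c1ccccc1)C(=O)OC
F2 | step 6 | bis[(R)-2-methoxy-2-oxo-1-phenylethyl] (1S,2S,3R,4S)-1-[4-(allyloxy)-3-methoxyphenyl]-7-(benzyloxy)-4-hydroxy-6-methoxy-1,2,3,4-tetrahydronaphthalene-2,3-dicarboxylate | C=CCOc1ccc([C@H]2c3cc(OCc4ccccc4)c(OC)cc3[C@@H](O)[C@H](C(=O)O[C@H](c5ccccc5)C(=O)OC)[C@H]2C(=O)O[C@H](c6ccccc6)C(=O)OC)cc1OC
F3 | step 6 | bis[(R)-2-methoxy-2-oxo-1-phenylethyl] (1S,2S,3S)-1-[4-(allyloxy)-3-methoxyphenyl]-7-(benzyloxy)-6-methoxy-1,2,3,4-tetrahydronaphthalene-2,3-dicarboxylate | C=CCOc1ccc([C@H]2c3cc(OCc4ccccc4)c(OC)cc3C[C@H](C(=O)O[C@H](c5ccccc5)C(=O)OC)[C@H]2C(=O)O[C@H](c6ccccc6)C(=O)OC)cc1OC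
F4 | step 7 | dimethyl (1S,2R,3S,4S)-1-[4-(allyloxy)-3-methoxyphenyl]-7-(benzyloxy)-4-[(1H-imidazol-1-ylcarbonothioyl)oxy]-6-methoxy-1,2,3,4-tetrahydronaphthalene-2,3-dicarboxylate | C=CCOc1ccc([C@H]2c3cc(OCc4ccccc4)c(OC)cc3[C@@H](OC(=S)n5ccnc5)[C@@H](C(=O)OC)[C@@H]2C(=O)OC)cc1OC
F5 | step 16 | (R)-2-{4-[(1S,2S,3R)-7-(benzyloxy)-6-methoxy-2,3-dimethyl-1,2,3,4-tetrahydronaphthalen-1-yl]-2-methoxyphenoxy}propanal | O=C[C@@H](C)Oc1ccc([C@H]2c3cc(OCc4ccccc4)c(OC)cc3C[C@@H](C)[C@@H]2C)cc1OC
F6 | step 16 | [4-(benzyloxy)-3-methoxyphenyl]titanium triisopropoxide | COc1cc([Ti](OC(C)C)(OC(C)C)OC(C)C)ccc1OCc1ccccc1
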